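**Compound numbers used throughout** (fixed by the order of the steps)
1 5-ethynyl-1,2,3-trimethoxybenzene; 2 N-methoxy-N-methylcarbamoyl chloride; 3 lithium acetylide of 1; 4 N-methoxy-N-methyl-3-(3,4,5-trimethoxyphenyl)prop-2-ynamide; 5 triacetic acid lactone; 6 dilithiated 5; 7 pyranone alkynyl ketone (key precursor); 8 acyclic methyl trioxo ester; 9 trihydroxyphenyl alkynyl ketone; 10 5,7-dihydroxy-3',4',5'-trimethoxyflavone; 11 its 6,8-dibromide; 12 5,7-dihydroxy-6,8,3',4',5'-pentamethoxyflavone; 13 Gardenin A.

Remark on the chemistry: ring atoms carry flavone numbers (O1, C2, C3, C4, C4a, C5 to C8, C8a; ring B primed). The carbons of the open polyketide chain are called chain C1 (ester carbon) to chain C9 (aryl-bearing alkyne carbon). Mg(OMe)2 and LiN(i-Pr)2 are assumed to be used as commercial solutions.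

## Analysis of the target

Gardenin A (13) is a flavone: a benzene ring A fused through C4a and C8a to a 4-pyranone ring C (O1, C2, C3, C4), with a 3,4,5-trimethoxyphenyl ring B on C2. It has no stereocentre and no stereogenic double bond, so the whole task is connectivity and the placing of nine oxygens. Ring A is hexasubstituted: C5 carries the only free hydroxyl, hydrogen-bonded to the C4 carbonyl, C6, C7 and C8 carry methoxyls, and C4a and C8a are the fusion atoms. The sensitive points are the pyranone, which hot strong base can open between O1 and C2 to a 2-hydroxyaryl 1,3-diketone, the electron-rich rings A and B, which over-react with electrophiles and oxidants, and the need to finish with six methyl ethers beside one unmethylated phenol. The difficulty therefore lies in ring A and not in any single carbon–carbon bond. The strategy rests on the fact that the oxygens on C5, C7 and C8a are mutually meta and that C4a, between C5 and C8a, carries the acyl carbon C4. Ring A is thus a C-acylated phloroglucinol, and with C4, C3 and C2 its carbons form one unbranched nine-carbon chain oxygenated at every second atom, which is a folded poly-β-carbonyl chain. Only the methoxyls on C6 and C8 fall outside this pattern, and they sit on the two nucleophilic carbons of the phloroglucinol, so they can be added after the fold; since the two oxygens ortho to the acyl carbon are equivalent in every intermediate from 9 to 13, closure or base-induced reopening of ring C has only one outcome.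

## Retrosynthetic reasoning

**13 ⇒ 12.** The O–CH3 bond at C7 is cut last. Of the two hydroxyls of 12, the one on C5 is locked in a hydrogen bond to the C4 carbonyl and is a poor nucleophile. The one on C7 is a vinylogous acid conjugated with that carbonyl and gives a free phenoxide. One equivalent of a methylating agent under carbonate base should therefore alkylate C7–OH alone, and the free C5 hydroxyl of 13 never needs a protecting group.

**12 ⇒ 11 ⇒ 10.** The C6–O and C8–O bonds are cut next, by way of the C–Br bonds of 11. These are the two oxygens a polyketide fold cannot supply. C6 and C8 of 10 are the ring A carbons that lie ortho or para to three oxygen donors, so an electrophilic bromine source should reach them before C3 or ring B. Copper-mediated exchange of both bromines for methoxyl then completes the oxygenation. Both positions receive the same group, so neither operation has a regiochemical question, and any opening and reclosure of ring C in the hot base is degenerate. What is gained is that ring A of 10 has only the phloroglucinol pattern.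

**10 ⇒ 9 ⇒ 8 ⇒ 7 (key step).** Two bonds are cut: O1–C2, which opens ring C to the alkynyl ketone 9, and the ring A bond from C4a to C5 (or, by symmetry, C8a), which unfolds 9 into the acyclic trioxo ester 8. Cutting C4–C4a instead would be the conventional acylation of a ready-made triphenol, but it would buy ring A and not make it. The cut at C4a is the one the oxygen pattern points to: in 8 the nucleophilic carbon (chain C6, between two ketones) and the electrophilic ester carbon (chain C1) are exactly six atoms apart. The alkyne in place of a fourth ketone keeps chain C8 from acting as a second nucleophile and delivers C2 at the right oxidation level. The lactone 7 is preferred to 8 as the isolable precursor because it ties up chain C1 and the chain C5 oxygen and so blocks premature cyclisation. The forward reaction has to open the lactone, fold the chain in the Claisen and not the aldol sense, and close ring C through oxygen on C2 in the six-membered mode.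

**7 ⇒ 4 + 5.** The C–C bond between the side-chain methylene and the ketone carbon (chain C6–C7) is cut. This divides 7 into the six-carbon lactone 5, a cheap commercial triketide equivalent, and the aryl-alkynyl acyl donor 4. In the forward direction 5 is deprotonated twice to 6, whose exocyclic carbon is the reactive site. The N-methoxy-N-methyl amide 4 is chosen because it stops at the ketone stage, so the acidic product cannot consume 6 and the alkynyl ketone is not exposed to nucleophiles until the quench.

**4 ⇒ 1 + 2.** The bond between the alkyne carbon and the amide carbonyl is cut, leading to the acetylide 3 of the commercial alkyne 1 and the commercial carbamoyl chloride 2. Ring B with its three methoxyls is bought intact.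

## Alternatives that were turned down

**Alternative 1:** Ring A is cut at C4a–C5 and traced to a cyclobutenone.
- Disconnection: dimethyl squarate A1 supplies C5 to C8 with their oxygens. The lithiated form of the dihydropyran 4-(tert-butyldimethylsilyloxy)-2-(3,4,5-trimethoxyphenyl)-3,4-dihydro-2H-pyran A2 supplies ring C with C4a and C8a. Addition and O-methylation give the 2,3,4-trimethoxy-4-(dihydropyranyl)cyclobutenone A3.
- Forward key step: heating A3 opens the four-membered ring and recloses six electrons onto the dihydropyran double bond (Moore rearrangement). This forms C4a–C5 and gives the chroman A4, with the former carbonyl carbon as the free C5 phenol.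
- For it: the hexasubstituted ring A appears in one step with all four oxygens placed and already differentiated. No late halogenation or selective methylation is needed. On this point it is stronger than the chosen route.
- Against it: A4 sits at the chroman oxidation level, so C2 and C4 are stereocentres made as mixtures only to be erased. Desilylation, oxidation at C4 and dehydrogenation across C2–C3 must follow. A2 takes several steps to make, and its lithiation at C6 competes with removal of the benzylic C2 hydrogen and with loss of the allylic silyloxy group. In A4 a benzylic silyloxy group lies ortho to the new phenol, so thermal loss of silanol to a quinone methide is a plausible leak.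
- Comparison: about ten steps against six. The chosen route places two methoxyls late, but it has no stereochemical or redox detours and reaches its key precursor in two steps.

**Alternative 2:** C3 is excised from ring C (bonds C2–C3 and C3–C4).
- Disconnection: this leads back to the fully methoxylated 2-aryl-3-(trimethylsilyloxy)benzofuran A5.
- Forward key step: dibromocarbene adds to the furan C2=C3 bond. The dibromocyclopropane opens with loss of bromide and the silyl group, which inserts one carbon and gives the 3-bromoflavone A6.
- For it: all oxygens are in place before the key step, so no C–O bond has to be made on ring A afterwards; this is an advantage over the chosen route. The ring expansion has good mechanistic analogy in dihalocarbene insertions into cyclic silyl enol ethers.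
- Against it: the C2=C3 bond of A5 is tetrasubstituted and flanked by ring B and the C4 methoxyl, so carbene addition should be slow. The alkoxide base can cleave the silyl ether first, giving an oxidation-prone enolate. A6 needs two corrective steps: removal of the C3 bromine and cleavage of the C5 methyl ether. Above all, A5 presupposes the hexasubstituted ring A, so the real difficulty of the target is moved into the precursor and not solved.
- Comparison: the chosen route makes ring A and ring C from an acyclic chain in one operation and starts from three simple commercial compounds.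

**Alternative 3:** The O1–C8a bond is cut.
- Disconnection: the precursor is the hydroquinone 1,3-diketone A7.
- Forward key step: two-electron anodic oxidation gives the acylquinone A8. Its diketone enol oxygen adds to the unsubstituted quinone carbon (6-endo-trig), and tautomerisation gives the 5,8-dihydroxyflavone A9. One methylation of the non-chelated C8 hydroxyl would then give 13.
- For it: the end-game is one step against three, and the ring A oxygens are fixed with certainty. On both points it is at least as strong as the chosen route.
- Against it: A9 has gained an oxygen substituent and should be oxidised more easily than A7. Over-oxidation to the flavone quinone, at the anode or by redox exchange with A8, is therefore expected. Methoxyquinones are vinylogous esters that exchange or hydrolyse in buffered water. A8 is a multiply activated electrophile open to addition of water. A7 itself needs a tetraoxygenated acetophenone that takes several steps to make.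
- Comparison: the chosen route never enters the quinone oxidation level, needs no electrochemical equipment and has air-stable phenols as intermediates. In exchange it accepts a longer end-game.

Key step: step 3

## Route

Step 1
Reactants: 1 5-ethynyl-1,2,3-trimethoxybenzene; 2 N-methoxy-N-methylcarbamoyl chloride
Product: 4 N-methoxy-N-methyl-3-(3,4,5-trimethoxyphenyl)prop-2-ynamide, via lithium acetylide 3 (not isolated)
Conditions: n-BuLi (1.05 equiv), THF, −78 °C; then 2 (1.1 equiv), −78 to 0 °C; aq. NH4Cl
Reagents that add atoms: none
Why: Deprotonation of the terminal alkyne and carbamoylation of the acetylide; the carbamoyl chloride is far more electrophilic than the amide formed, so the reaction should stop at 4.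

Step 2
Reactants: 4 N-methoxy-N-methyl-3-(3,4,5-trimethoxyphenyl)prop-2-ynamide; 5 triacetic acid lactone (4-hydroxy-6-methyl-2H-pyran-2-one)
Product: 7 4-hydroxy-6-[2-oxo-4-(3,4,5-trimethoxyphenyl)but-3-yn-1-yl]-2H-pyran-2-one, via dilithiated lactone 6 (not isolated)
Conditions: 5 (1.3 equiv), LiN(i-Pr)2 (LDA, 2.7 equiv), THF, −78 to 0 °C; then 4 (1.0 equiv), −78 to −40 °C; poured into cold 1 M aq. HCl
Reagents that add atoms: none
Why: Weinreb ketone synthesis with a dianion: the first deprotonation protects the ring as its 4-oxide, the second makes the 6-methyl carbon the nucleophile, and the N-methoxy-N-methyl amide should stop at the ketone stage; the cold acid quench keeps the liberated amines protonated and away from the alkynyl ketone.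

Step 3
Reactants: 7 4-hydroxy-6-[2-oxo-4-(3,4,5-trimethoxyphenyl)but-3-yn-1-yl]-2H-pyran-2-one
Product: 10 5,7-dihydroxy-3',4',5'-trimethoxyflavone, via acyclic trioxo ester 8 (not isolated), via trihydroxyphenyl ynone 9 (not isolated)
Conditions: Mg(OMe)2 (6 equiv), MeOH, reflux, Ar; then 2 M aq. HCl to pH 1, 50 °C
Reagents that add atoms: none
Why: Proposed new method: Mg-bound methoxide opens the lactone of 7 at its carbonyl carbon to the chelated trioxo ester 8, in which the alkynyl ketone at chain C7 stands for the last 1,3-dicarbonyl unit; the chain C6 methylene, flanked by the chain C5 and C7 carbonyls, then attacks the ester carbon chain C1 in a Claisen condensation (6-exo-trig, new bond from C4a to the carbon that becomes C5 or, by symmetry, C8a), methoxide leaves and the triketone enolises to the acylphloroglucinol 9, which is ring A. Ring C closes when either of the two equivalent ortho phenol oxygens of 9 adds to the alkyne carbon that becomes C2 (6-endo-dig, new bond O1–C2), directly or after reversible conjugate addition of methoxide to the triple bond, in which case the closure is an addition–elimination at the same carbon that the acid stage completes. The closest known reactions are the Mg(OMe)2-induced opening and Claisen cyclisation of 6-(2-oxoalkyl)-4-hydroxypyran-2-ones and of 3,5,7-trioxo esters to acylphloroglucinols, and the cyclisation of 2-hydroxyaryl alkynyl ketones to flavones; new are the passage of an alkynyl ketone through the Claisen stage and the union of both closures in one flask. No stereocentre is formed. Claisen instead of aldol folding (chain C2 onto the chain C7 ketone, which would give a resorcylic ester) is expected because the strongly basic, ester-preserving medium ionises the chain C4 and C6 methylenes first, so that the chain C7 carbonyl is tied up as a magnesium-chelated enolate while the ester carbonyl stays electrophilic. Six- rather than five-membered closure of ring C is the Michael-type mode, and it is reinforced by the protic methoxide medium and the acid finish, under which every species oxygenated at C2 collapses to the pyranone. Chelation of the chain C5 and C7 oxygens by magnesium also turns the chain C5 enolate oxygen away from the alkyne and so holds back premature O-cyclisation of the open chain. The net change is an isomerisation of 7, so no atom of the reagent remains in 10.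

Step 4
Reactants: 10 5,7-dihydroxy-3',4',5'-trimethoxyflavone
Product: 11 6,8-dibromo-5,7-dihydroxy-3',4',5'-trimethoxyflavone
Conditions: NBS (2.05 equiv), DMF, 0 °C to rt, dark
Reagents that add atoms: N-bromosuccinimide, O=C1CCC(=O)N1Br
Why: Electrophilic aromatic bromination; C6 and C8 each lie ortho or para to three oxygen donors and should react well before C3 or the ring B positions C2' and C6', which are deactivated by the pyranone and hindered.

Step 5
Reactants: 11 6,8-dibromo-5,7-dihydroxy-3',4',5'-trimethoxyflavone
Product: 12 5,7-dihydroxy-6,8,3',4',5'-pentamethoxyflavone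
Conditions: NaOMe (12 equiv, 25% in MeOH), CuBr (0.4 equiv), DMF, 110 °C, Ar; then aq. HCl
Reagents that add atoms: sodium methoxide, C[O-].[Na+]
Why: Ullmann-type copper-mediated methoxylation of aryl bromides, the standard conversion of bromo-5,7-dihydroxyflavones into their methoxy analogues with the phenoxides left free; because C6 and C8 carry the same group, opening and reclosure of ring C in the hot base (Wessely–Moser isomerisation) returns the same compound.

Step 6
Reactants: 12 5,7-dihydroxy-6,8,3',4',5'-pentamethoxyflavone
Product: 13 Gardenin A (5-hydroxy-6,7,8,3',4',5'-hexamethoxyflavone)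
Conditions: Me2SO4 (1.1 equiv), K2CO3 (1.5 equiv), acetone, 45 °C
Reagents that add atoms: dimethyl sulfate, COS(=O)(=O)OC
Why: Williamson O-methylation with one equivalent of reagent; the C7 hydroxyl is the more acidic and gives a free phenoxide, whereas the C5 hydroxyl is hydrogen-bonded to the C4 carbonyl and should not be alkylated under carbonate conditions.

## Compound list

1 | 5-ethynyl-1,2,3-trimethoxybenzene | C#Cc1cc(OC)c(OC)c(OC)c1 | starting material
2 | N-methoxy-N-methylcarbamoyl chloride | CON(C)C(Cl)=O | starting material
3 | lithium (3,4,5-trimethoxyphenyl)acetylide (not isolated) | [Li]C#Cc1cc(OC)c(OC)c(OC)c1 | intermediate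
4 | N-methoxy-N-methyl-3-(3,4,5-trimethoxyphenyl)prop-2-ynamide | CON(C)C(=O)C#Cc1cc(OC)c(OC)c(OC)c1 | intermediate
5 | triacetic acid lactone (4-hydroxy-6-methyl-2H-pyran-2-one) | Cc1cc(O)cc(=O)o1 | starting material
6 | dilithiated triacetic acid lactone, lithium 6-(lithiomethyl)-2-oxo-2H-pyran-4-olate (not isolated) | [Li]Cc1cc(O[Li])cc(=O)o1 | intermediate
7 | 4-hydroxy-6-[2-oxo-4-(3,4,5-trimethoxyphenyl)but-3-yn-1-yl]-2H-pyran-2-one | COc1cc(C#CC(=O)Cc2cc(O)cc(=O)o2)cc(OC)c1OC | intermediate
8 | methyl 3,5,7-trioxo-9-(3,4,5-trimethoxyphenyl)non-8-ynoate (present as its magnesium chelate, not isolated) | COC(=O)CC(=O)CC(=O)CC(=O)C#Cc1cc(OC)c(OC)c(OC)c1 | intermediate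
9 | 1-(2,4,6-trihydroxyphenyl)-3-(3,4,5-trimethoxyphenyl)prop-2-yn-1-one (not isolated) | COc1cc(C#CC(=O)c2c(O)cc(O)cc2O)cc(OC)c1OC | intermediate
10 | 5,7-dihydroxy-3',4',5'-trimethoxyflavone | COc1cc(-c2cc(=O)c3c(O)cc(O)cc3o2)cc(OC)c1OC | intermediate
11 | 6,8-dibromo-5,7-dihydroxy-3',4',5'-trimethoxyflavone | COc1cc(-c2cc(=O)c3c(O)c(Br)c(O)c(Br)c3o2)cc(OC)c1OC | intermediate
12 | 5,7-dihydroxy-6,8,3',4',5'-pentamethoxyflavone | COc1cc(-c2cc(=O)c3c(O)c(OC)c(O)c(OC)c3o2)cc(OC)c1OC | intermediate
13 | Gardenin A (5-hydroxy-6,7,8,3',4',5'-hexamethoxyflavone) | COc1cc(-c2cc(=O)c3c(O)c(OC)c(OC)c(OC)c3o2)cc(OC)c1OC | target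

## Step count and risk

Total step count: 6. Longest linear sequence: 6 steps (1 → 4 → 7 → 10 → 11 → 12 → 13).

**Step 3 (key step, the one labelled as a new method).**
- What may go wrong: the alkynyl ketone may be consumed by oxygen nucleophiles before the carbon–carbon bond forms. This would be O-cyclisation of the opened chain onto the triple bond, or irreversible solvent addition followed by fragmentation. Also possible are folding in the aldol sense, five-membered closure of ring C, and simple re-lactonisation on acidification without net change. The cause is that an alkynyl ketone is a stronger Michael acceptor than the aryl or alkyl ketones for which the magnesium-mediated Claisen fold is established.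
- Fallback (known chemistry, sets out from 4, returns at 10): ring A is taken as a ready-made triphenol. Phloroglucinol F1 is converted into 1,3,5-tris(methoxymethoxy)benzene F2 (MOMCl, i-Pr2NEt, CH2Cl2). F2 is lithiated between two acetal oxygens (n-BuLi, THF, 0 °C) to 2,4,6-tris(methoxymethoxy)phenyllithium F3. F3 is acylated by 4 at −78 °C to 1-[2,4,6-tris(methoxymethoxy)phenyl]-3-(3,4,5-trimethoxyphenyl)prop-2-yn-1-one F4. Et2NH in EtOH adds to the triple bond to give (E)-3-(diethylamino)-1-[2,4,6-tris(methoxymethoxy)phenyl]-3-(3,4,5-trimethoxyphenyl)prop-2-en-1-one F5. HCl in aqueous MeOH at 60 °C then removes the three acetals and closes ring C by addition–elimination at C2, giving 10.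

**Step 2.**
- What may go wrong: conjugate addition of the dianion to the triple bond of 4 in place of attack at the amide carbonyl, and incomplete second deprotonation because the lithium salt of 5 is poorly soluble in THF.
- Fallback (sets out from 1 and 5, returns at 7): the acyl donor is replaced by an aldehyde and the oxidation state is corrected afterwards. The acetylide 3 is formylated with DMF to 3-(3,4,5-trimethoxyphenyl)prop-2-ynal F6. The dianion 6 adds to the aldehyde carbonyl at −78 °C to give racemic 4-hydroxy-6-[2-hydroxy-4-(3,4,5-trimethoxyphenyl)but-3-yn-1-yl]-2H-pyran-2-one F7. MnO2 in acetone/CH2Cl2 oxidises the propargylic alcohol to 7.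

**Step 5.**
- What may go wrong: loss of bromine by reduction before exchange, and incomplete exchange at the doubly flanked C6. A bromine ortho and para to phenoxide oxygens is a positive-bromine donor, and hot methoxide is a hydride source.
- Fallback (sets out from 11, returns at 12): the phenoxides are removed from the exchange step. BnBr and K2CO3 in DMF at 70 °C give 5,7-bis(benzyloxy)-6,8-dibromo-3',4',5'-trimethoxyflavone F8. NaOMe and CuBr in DMF/MeOH at 110 °C give 5,7-bis(benzyloxy)-6,8,3',4',5'-pentamethoxyflavone F9. Hydrogenolysis (H2, Pd/C, EtOAc) gives 12.

**Step 6.**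
- What may go wrong: slow alkylation of the C7 hydroxyl, which is flanked by two methoxyls. Forcing the reaction then erodes the selectivity against the C5 hydroxyl.
- Fallback (sets out from 12, returns at 13): selectivity is obtained by cleavage instead of by formation. Excess MeI with K2CO3 in DMF at 60 °C gives 5,6,7,8,3',4',5'-heptamethoxyflavone F10. BCl3 in CH2Cl2 at −20 to 0 °C then removes only the methyl ether peri to the C4 carbonyl, through a six-membered boron chelate, to give 13.

## Further compounds

F1 | step 3 | phloroglucinol | Oc1cc(O)cc(O)c1
F2 | step 3 | 1,3,5-tris(methoxymethoxy)benzene | COCOc1cc(OCOC)cc(OCOC)c1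
F3 | step 3 | 2,4,6-tris(methoxymethoxy)phenyllithium | [Li]c1c(OCOC)cc(OCOC)cc1OCOC
F4 | step 3 | 1-[2,4,6-tris(methoxymethoxy)phenyl]-3-(3,4,5-trimethoxyphenyl)prop-2-yn-1-one | COCOc1cc(OCOC)c(C(=O)C#Cc2cc(OC)c(OC)c(OC)c2)c(OCOC)c1
F5 | step 3 | (E)-3-(diethylamino)-1-[2,4,6-tris(methoxymethoxy)phenyl]-3-(3,4,5-trimethoxyphenyl)prop-2-en-1-one | CCN(CC)/C(c1cc(OC)c(OC)c(OC)c1)=C/C(=O)c1c(OCOC)cc(OCOC)cc1OCOC
F6 | step 2 | 3-(3,4,5-trimethoxyphenyl)prop-2-ynal | O=CC#Cc1cc(OC)c(OC)c(OC)c1
F7 | step 2 | 4-hydroxy-6-[2-hydroxy-4-(3,4,5-trimethoxyphenyl)but-3-yn-1-yl]-2H-pyran-2-one (racemic) | COc1cc(C#CC(O)Cc2cc(O)cc(=O)o2)cc(OC)c1OC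
F8 | step 5 | 5,7-bis(benzyloxy)-6,8-dibromo-3',4',5'-trimethoxyflavone | COc1cc(-c2cc(=O)c3c(OCc4ccccc4)c(Br)c(OCc4ccccc4)c(Br)c3o2)cc(OC)c1OC
F9 | step 5 | 5,7-bis(benzyloxy)-6,8,3',4',5'-pentamethoxyflavone | COc1cc(-c2cc(=O)c3c(OCc4ccccc4)c(OC)c(OCc4ccccc4)c(OC)c3o2)cc(OC)c1OC
F10 | step 6 | 5,6,7,8,3',4',5'-heptamethoxyflavone | COc1cc(-c2cc(=O)c3c(OC)c(OC)c(OC)c(OC)c3o2)cc(OC)c1OC
A1 | alternative 1 | dimethyl squarate (3,4-dimethoxycyclobut-3-ene-1,2-dione) | COC1=C(OC)C(=O)C1=O
A2 | alternative 1 | 4-(tert-butyldimethylsilyloxy)-2-(3,4,5-trimethoxyphenyl)-3,4-dihydro-2H-pyran (diastereomer mixture) | CC(C)(C)[Si](C)(C)OC1CC(c2cc(OC)c(OC)c(OC)c2)OC=C1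
A3 | alternative 1 | 4-[4-(tert-butyldimethylsilyloxy)-2-(3,4,5-trimethoxyphenyl)-3,4-dihydro-2H-pyran-6-yl]-2,3,4-trimethoxycyclobut-2-en-1-one (diastereomer mixture) | O=C1C(OC)=C(OC)C1(OC)C1=CC(O[Si](C)(C)C(C)(C)C)CC(c2cc(OC)c(OC)c(OC)c2)O1
A4 | alternative 1 | 4-(tert-butyldimethylsilyloxy)-5-hydroxy-6,7,8-trimethoxy-2-(3,4,5-trimethoxyphenyl)chroman (diastereomer mixture) | Oc1c(OC)c(OC)c(OC)c2OC(c3cc(OC)c(OC)c(OC)c3)CC(O[Si](C)(C)C(C)(C)C)c12
A5 | alternative 2 | 4,5,6,7-tetramethoxy-2-(3,4,5-trimethoxyphenyl)-3-(trimethylsilyloxy)benzofuran | COc1cc(-c2oc3c(OC)c(OC)c(OC)c(OC)c3c2O[Si](C)(C)C)cc(OC)c1OC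
A6 | alternative 2 | 3-bromo-5,6,7,8,3',4',5'-heptamethoxyflavone | COc1cc(-c2oc3c(OC)c(OC)c(OC)c(OC)c3c(=O)c2Br)cc(OC)c1OC
A7 | alternative 3 | 1-(2,5-dihydroxy-3,4-dimethoxyphenyl)-3-(3,4,5-trimethoxyphenyl)propane-1,3-dione | COc1cc(C(=O)CC(=O)c2cc(O)c(OC)c(OC)c2O)cc(OC)c1OC
A8 | alternative 3 | 2,3-dimethoxy-5-[3-oxo-3-(3,4,5-trimethoxyphenyl)propanoyl]-1,4-benzoquinone | COC1=C(OC)C(=O)C(C(=O)CC(=O)c2cc(OC)c(OC)c(OC)c2)=CC1=O
A9 | alternative 3 | 5,8-dihydroxy-6,7,3',4',5'-pentamethoxyflavone | COc1c(OC)c(O)c2c(=O)cc(-c3cc(OC)c(OC)c(OC)c3)oc2c1O
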